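**Assumptions (one line):** The curcuminoid is made as the 1,3-diketone and exists as the enol drawn in the target. The target stereodescriptors, read from the SMILES in ring numbering C1(OAr), C4(OH), C6(side chain) and side-chain C7, are 1R,4S,6R,7S. Catalyst enantiomers are chosen to match these and confirmed by screening.

## Retrosynthetic overview
1. The target is disconnected at the two enone C=C bonds by a Pabon-type boron-mediated double condensation. This joins the vanillin-ether aldehyde, p-coumaroylacetone and the acetylacetone carbon.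
2. The aryl ether is formed by Mitsunobu inversion of vanillin onto a (1S)-cyclohexenol. That alcohol comes from catalyst-controlled reduction of the ring ketone.
3. The C6–C7 bond and both stereocenters come from an organocatalytic α′-Mukaiyama–Michael addition. The donor is the silyl dienol ether of a 4-silyloxy-3-methylcyclohexenone. The acceptor is 2-methylhepta-2,5-dien-4-one.
4. The C4 stereocenter comes from a direct organocatalytic γ-hydroxylation of commercial 3-methylcyclohexenone.
5. No carbocycle is built. The cyclohexene is commercial, and the arene rings come from vanillin and 4-hydroxybenzaldehyde.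

## Route

**Step 1**
Reactants: 1 (3-methylcyclohex-2-en-1-one); 2 ((±)-2-(phenylsulfonyl)-3-phenyloxaziridine)
Product: 3 ((S)-4-hydroxy-3-methylcyclohex-2-en-1-one)
Conditions: 2 (1.3 equiv), tert-leucine-derived primary amino-amide (20 mol%), PhCO2H (20 mol%), CHCl3, 4 °C, 72 h; aq. NaHCO3
Reagents that add atoms: 2, O=S(=O)(c1ccccc1)N1OC1c1ccccc1 (transfers one O)
Why: Proposed new method: the primary amine condenses with the enone to give the endocyclic linear dienamine (C1=C2–C3(Me)=C4). Its γ-ring carbon C4 is the nucleophilic terminus, and the catalyst amide N–H binds the oxaziridine and delivers O to one face of C4 (S). Hydrolysis of the γ-hydroxy iminium releases 3. The closest known reactions are oxaziridine α-hydroxylation of enamines and dienamine γ-amination of enals. Ring-CH2 over CH3 selectivity, a cyclic β-substituted enone and O-transfer have not been shown together.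

**Step 2**
Reactants: 3; 4 (TBSCl)
Product: 5 ((S)-4-(TBSO)-3-methylcyclohex-2-en-1-one)
Conditions: imidazole, DMF, 0 °C → rt, 6 h
Reagents that add atoms: 4, CC(C)(C)[Si](C)(C)Cl
Why: Standard silylation of a secondary alcohol. It protects C4 and leaves the stereocenter untouched.

**Step 3**
Reactants: 5; 6 (TMSCl)
Product: 7 (tert-butyldimethyl{[(1S)-2-methyl-4-(trimethylsilyloxy)cyclohexa-2,4-dien-1-yl]oxy}silane)
Conditions: LiHMDS, THF, −78 °C, 1 h; TMSCl; non-aqueous pentane work-up
Reagents that add atoms: 6, C[Si](C)(C)Cl
Why: Kinetic deprotonation at the α′ carbon (C6) gives the cross-conjugated 2-silyloxy-diene. The C2=C3 enone alkene is kept, and the sp3 C4 stereocenter is not touched.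

**Step 4**
Reactants: 8 (crotonaldehyde); 9 (2-methylprop-1-en-1-ylmagnesium bromide)
Product: 10 ((E)-2-methylhepta-2,5-dien-4-ol)
Conditions: THF, −78 °C; sat. NH4Cl
Reagents that add atoms: 9, CC(C)=C[Mg]Br
Why: Chemoselective 1,2-Grignard addition to an enal. No stereocenter is formed that matters, because the alcohol is oxidized next.

**Step 5**
Reactants: 10
Product: 11 ((E)-2-methylhepta-2,5-dien-4-one)
Conditions: MnO2 (10 equiv), CH2Cl2, rt, 4 h
Reagents that add atoms: none
Why: MnO2 oxidizes the bis-allylic alcohol selectively to the cross-conjugated dienone, the Michael acceptor.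

**Step 6**
Reactants: 7; 11
Product: 12 ((4S,6R)-4-(TBSO)-3-methyl-6-[(2S)-6-methyl-4-oxohept-5-en-2-yl]cyclohex-2-en-1-one)
Conditions: chiral imidodiphosphorimidate IDPi (5 mol%), pentane/CH2Cl2 4:1, −40 °C, 48 h; then AcOH/H2O/THF, rt
Reagents that add atoms: none (TMS is lost on work-up)
Why: Silylium-based organocatalytic Mukaiyama–Michael addition. The diene attacks the less hindered, more electrophilic crotonyl enone at C6, and the hindered β,β-dimethyl enone stays intact. The donor face anti to the pseudo-axial C4-OTBS gives C6 trans to C4. The chiral IDPi selects the acceptor face, giving 7S.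

**Step 7**
Reactants: 12
Product: 13 ((1S,4S,6R)-4-(TBSO)-3-methyl-6-[(2S)-6-methyl-4-oxohept-5-en-2-yl]cyclohex-2-en-1-ol)
Conditions: Me-CBS (20 mol%; the enantiomer that gives the (1S)-alcohol), BH3·SMe2 (0.6 equiv), THF, −30 °C, 2 h
Reagents that add atoms: none
Why: CBS reduction delivers hydride to the face anti to C6, so the OH is cis to the C6 substituent (1S). The ring ketone is more reactive than the hindered acyclic dienone.

**Step 8**
Reactants: 13; 14 (vanillin)
Product: 15 (3-methoxy-4-{[(1R,4S,6R)-4-(TBSO)-3-methyl-6-[(2S)-6-methyl-4-oxohept-5-en-2-yl]cyclohex-2-en-1-yl]oxy}benzaldehyde)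
Conditions: PPh3, DIAD, THF, 0 °C → rt, 12 h
Reagents that add atoms: vanillin 14, COc1cc(C=O)ccc1O (PPh3 and DIAD leave none)
Why: Mitsunobu etherification of the acidic phenol proceeds by SN2 with inversion at C1 (1S to 1R). The aryloxy group ends cis to C4-O and trans to C6.

**Step 9**
Reactants: 15
Product: 16 (3-methoxy-4-{[(1R,4S,6R)-4-hydroxy-3-methyl-6-[(2S)-6-methyl-4-oxohept-5-en-2-yl]cyclohex-2-en-1-yl]oxy}benzaldehyde)
Conditions: TBAF, AcOH (1:1), THF, 0 °C → rt, 4 h
Reagents that add atoms: none
Why: Buffered fluoride removes the TBS group. The acid-labile allylic aryl ether, the enone and the aldehyde survive, and no stereocenter is touched.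

**Step 10**
Reactants: 17 (acetylacetone); 18 (4-hydroxybenzaldehyde)
Product: 19 ((E)-6-(4-hydroxyphenyl)hex-5-ene-2,4-dione, p-coumaroylacetone)
Conditions: 17 (3 equiv), B2O3, B(OBu)3, n-BuNH2 (cat.), EtOAc, 60 °C; 0.4 M HCl, 60 °C
Reagents that add atoms: none beyond the numbered reactants
Why: Pabon condensation. Boron masks the central carbon, and excess diketone favors mono-condensation.

**Step 11**
Reactants: 16; 19
Product: 20 (target, demethoxybisabolocurcumin ether)
Conditions: B2O3, B(OBu)3, n-BuNH2 (cat.), EtOAc, 40 °C, 16 h; 0.4 M HCl (aq), 60 °C, 1 h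
Reagents that add atoms: none beyond the numbered reactants
Why: Pabon Knoevenagel-type condensation of the remaining acetyl CH3 of 19 with aldehyde 16 gives the unsymmetrical curcuminoid. The ring stereocenters are far from the reacting centers and are not affected.

## Compound list
1 | 3-methylcyclohex-2-en-1-one | CC1=CC(=O)CCC1 | starting material
2 | (±)-2-(phenylsulfonyl)-3-phenyloxaziridine | O=S(=O)(c1ccccc1)N1OC1c1ccccc1 | starting material (reagent)
3 | (S)-4-hydroxy-3-methylcyclohex-2-en-1-one | O=C1C=C(C)[C@@H](O)CC1 | intermediate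
4 | tert-butyldimethylsilyl chloride | CC(C)(C)[Si](C)(C)Cl | starting material
5 | (S)-4-(TBSO)-3-methylcyclohex-2-en-1-one | O=C1C=C(C)[C@@H](O[Si](C)(C)C(C)(C)C)CC1 | intermediate
6 | trimethylsilyl chloride | C[Si](C)(C)Cl | starting material
7 | silyl dienol ether of 5 | C[Si](C)(C)OC1=CC[C@H](O[Si](C)(C)C(C)(C)C)C(C)=C1 | intermediate
8 | crotonaldehyde | C/C=C/C=O | starting material
9 | 2-methylprop-1-en-1-ylmagnesium bromide | CC(C)=C[Mg]Br | starting material
10 | (E)-2-methylhepta-2,5-dien-4-ol | C/C=C/C(O)C=C(C)C | intermediate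
11 | (E)-2-methylhepta-2,5-dien-4-one | C/C=C/C(=O)C=C(C)C | intermediate
12 | Michael adduct ketone | O=C1C=C(C)[C@@H](O[Si](C)(C)C(C)(C)C)C[C@@H]1[C@@H](C)CC(=O)C=C(C)C | intermediate
13 | (1S)-allylic alcohol | O[C@@H]1C=C(C)[C@@H](O[Si](C)(C)C(C)(C)C)C[C@@H]1[C@@H](C)CC(=O)C=C(C)C | intermediate
14 | vanillin | COc1cc(C=O)ccc1O | starting material
15 | TBS-protected aryl ether aldehyde | COc1cc(C=O)ccc1O[C@H]1C=C(C)[C@@H](O[Si](C)(C)C(C)(C)C)C[C@@H]1[C@@H](C)CC(=O)C=C(C)C | intermediate
16 | hydroxy aryl ether aldehyde | COc1cc(C=O)ccc1O[C@H]1C=C(C)[C@@H](O)C[C@@H]1[C@@H](C)CC(=O)C=C(C)C | intermediate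
17 | acetylacetone | CC(=O)CC(C)=O | starting material
18 | 4-hydroxybenzaldehyde | O=Cc1ccc(O)cc1 | starting material
19 | p-coumaroylacetone | CC(=O)CC(=O)/C=C/c1ccc(O)cc1 | intermediate
20 | demethoxybisabolocurcumin ether | COc1cc(/C=C/C(O)=C/C(=O)/C=C/c2ccc(O)cc2)ccc1O[C@H]1C=C(C)[C@@H](O)C[C@@H]1[C@@H](C)CC(=O)C=C(C)C | target

## Totals
Total steps: 11. Longest linear sequence: 8 (steps 1, 2, 3, 6, 7, 8, 9, 11).

## Three steps most likely to fail
1. **Step 1 (new γ-hydroxylation).** Risks are amine oxidation by the oxaziridine, α′ or CH3 attack instead of ring C4, and low ee.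
   - Fallback (known chemistry): 1,3-cyclohexadiene + ¹O2 (O2, TPP, hν) gives the endoperoxide. Cinchona-catalysed desymmetrizing Kornblum–DeLaMare rearrangement gives (S)-4-hydroxycyclohex-2-enone. Then TBSCl, Me2CuLi/TMSCl, and Pd(OAc)2 Saegusa dehydrogenation give 5.
2. **Step 6 (Mukaiyama–Michael).** Risks are a competing double-Michael to a bicyclo[2.2.2]octanone, attack on the wrong enone, and poor C7 control.
   - Fallback: add diarylprolinol-silyl-ether iminium catalysis of crotonaldehyde to 7, then isobutenylMgBr addition and MnO2 oxidation to build the dienone after the C–C bond is formed.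
3. **Step 7 (CBS reduction), with the Mitsunobu in step 8.** Risks are the wrong C1 epimer, reduction of the side-chain dienone, and elimination in the Mitsunobu.
   - Fallback: non-selective Luche reduction. If the OH ends cis to OTBS, switch the etherification to SNAr of the alkoxide with 4-fluoro-3-methoxybenzaldehyde, which retains configuration, in place of the Mitsunobu.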